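**Retrosynthetic overview**
1. Target 15 ⇐ dimethoxyquinone 14 (selective hydrolysis of one OMe) ⇐ acid 12 + 2,5‑dimethoxybenzoquinone 13, joined at C15–C3′ by a photochemical decarboxylative radical coupling (last C–C bond).
2. Acid 12 ⇐ bicyclic enone 7: C9 quaternary centre by enolate alkylation, 8‑Me by methylenation/hydrogenation, C4=CH2 carried as a masked Peterson precursor and released late.
3. Enone 7 ⇐ Diels–Alder of (R)‑carvone 3 with siloxydiene 2 (cis ring fusion, sets C5/C10), then excision of the isopropenyl control group.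
4. Ring order: ring A (bought as carvone) → ring B (Diels–Alder) → quinone ring (bought intact, attached last).

Assumption: the SMILES is read as (5R,8S,9R,10S), cis‑fused, i.e. 5‑epi‑ilimaquinone. Locants are avarane numbering (decalin C1–C10; C11 = exocyclic CH2 on C4; C15 = CH2 on C9). α/β refer to the drawing with the 8‑ and 9‑methyls β; the target is 5α‑Me, 10α‑H, 8β‑Me, 9β‑Me, 9α‑CH2.

**Step 1**
Reactants: 1 pent‑1‑en‑3‑one
Product: 2 (Z)‑3‑(tert‑butyldimethylsilyloxy)penta‑1,3‑diene
Conditions: TBSOTf, Et3N, CH2Cl2, −78 → 0 °C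
Reagents that add atoms: TBSOTf, CC(C)(C)[Si](C)(C)OS(=O)(=O)C(F)(F)F
Why: Soft enolisation/O‑silylation gives the Z silyl dienol ether, with the terminal methyl "outside" so the diene can reach s‑cis.

**Step 2**
Reactants: 3 (R)‑(−)‑carvone; 2
Product: 4 cis‑fused adduct: 2α‑isopropenyl‑5α‑methyl‑10α‑H‑9β‑methyl‑8‑(TBSO)‑Δ7‑octalin‑4‑one
Conditions: AlBr3/AlMe3 (5:1, 0.3 equiv), toluene–CH2Cl2, −10 °C; Et3N quench
Reagents that add atoms: none
Why: Lewis‑acid Diels–Alder; the siloxy group makes C9 the nucleophilic terminus, so it bonds to the enone β‑carbon C10 ("para" to OSi), and the diene adds anti to the isopropenyl group, giving the cis fusion and setting C5 and C10 from the carvone stereocentre. The C9 configuration is irrelevant because C9 is re‑enolised in step 6.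

**Step 3**
Reactants: 4
Product: 5 the C4 adduct: 4‑(triethylsilyloxy)‑4‑(trimethylsilylmethyl) derivative of 4 (C4 epimers, both used)
Conditions: TMSCH2Li, CeCl3, THF, −78 °C; pH 7 work‑up; then TESOTf, 2,6‑lutidine, CH2Cl2, −78 → 0 °C
Reagents that add atoms: TMSCH2Li, [Li]C[Si](C)(C)C; TESOTf, CC[Si](CC)(CC)OS(=O)(=O)C(F)(F)F
Why: Peterson‑reagent 1,2‑addition to the only free carbonyl (C8 is still a silyl enol ether), then O‑silylation. The β‑silyloxy silane is a latent C4=CH2 that tolerates ozone, LDA, ylide and H2; the new C4 centre is destroyed later.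

**Step 4**
Reactants: 5
Product: 6 enone: Δ6‑8‑one (C9 β‑Me, α‑H), C4 masked, 2α‑isopropenyl
Conditions: Pd(OAc)2, O2 (1 atm), DMSO, 45 °C
Reagents that add atoms: none
Why: Saegusa–Ito oxidation; the C7 palladium enolate can only β‑hydride eliminate toward C6, which blocks C7 and leaves C9‑H as the only enolisable position.

**Step 5**
Reactants: 6
Product: 7 nor‑enone: as 6 with C2 = CH2
Conditions: O3, MeOH–CH2Cl2, −78 °C (indicator end‑point); then FeSO4·7H2O, PhSH, −78 °C → rt
Reagents that add atoms: none (H from PhSH)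
Why: Hydrodealkenylation: ozone takes the electron‑rich isopropenyl (the enone alkene is deactivated); Fe(II) reduction of the α‑methoxy hydroperoxide, β‑scission and H‑atom transfer from the thiol replace the control group by H. C5 and C10 are untouched, and thiol conjugate addition is disfavoured at the neopentyl enone β‑carbon C6.

**Step 6**
Reactants: 7; 8 benzyl bromoacetate
Product: 9 9α‑(benzyloxycarbonylmethyl)‑9β‑methyl enone
Conditions: LDA, THF, −78 °C; then 8, DMPU, −78 → −20 °C
Reagents that add atoms: benzyl bromoacetate, BrCC(=O)OCc1ccccc1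
Why: Kinetic α′‑enolate alkylation; C9 is the only acidic site (C7 is vinylic, C5 is quaternary, C4 is masked). The electrophile is expected to enter on the α face, anti to the ring‑A carbon C1 on the adjacent C10, setting C9 with CH2 α and Me β.

**Step 7**
Reactants: 9
Product: 10 8‑methylene‑Δ6 diene
Conditions: Ph3PCH3Br, KHMDS, THF, 0 → 50 °C
Reagents that add atoms: methylenetriphenylphosphorane (from Ph3PCH3Br), C=P(c1ccccc1)(c1ccccc1)c1ccccc1
Why: Wittig methylenation of the only ketone; the ester is inert to the non‑stabilised ylide under these conditions and the O‑silylated carbinol cannot undergo premature Peterson elimination.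

**Step 8**
Reactants: 10
Product: 11 saturated acid: 8β‑methyl, 9α‑CH2CO2H, C4 still masked
Conditions: H2 (3 atm), 10% Pd/C, EtOAc–EtOH, rt
Reagents that add atoms: none
Why: Heterogeneous hydrogenation saturates C6=C7 and C8=CH2 and hydrogenolyses the benzyl ester in one operation. The bulky C4 centre holds ring A over the β face of ring B (C1 syn‑axial to C8), so hydrogen should arrive from the α face and give 8β‑Me, cis to 9β‑Me.

**Step 9**
Reactants: 11
Product: 12 2‑[(1R,2S,4aR,8aS)‑1,2,4a‑trimethyl‑5‑methylidenedecahydronaphthalen‑1‑yl]acetic acid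
Conditions: 48% aq HF, MeCN, 0 °C → rt
Reagents that add atoms: none
Why: HF cleaves the TES ether and the tertiary β‑hydroxysilane undergoes acid‑promoted Peterson elimination. The β‑silyl‑stabilised cation can only lose TMS, so only the exocyclic C4=C11 alkene forms and no stereocentre is touched.

**Step 10**
Reactants: 12; 13 2,5‑dimethoxy‑1,4‑benzoquinone (4 equiv)
Product: 14 2,5‑dimethoxy‑3‑{[(1R,2S,4aR,8aS)‑1,2,4a‑trimethyl‑5‑methylidenedecahydronaphthalen‑1‑yl]methyl}‑1,4‑benzoquinone
Conditions: N‑hydroxypyridine‑2‑thione, DCC, DMAP (cat.), CH2Cl2, 0 °C, dark; then 13, visible light (W lamp or 450 nm LED), 0 °C → rt; Et3N/air work‑up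
Reagents that add atoms: 2,5‑dimethoxy‑1,4‑benzoquinone, COC1=CC(=O)C(OC)=CC1=O
Why: Proposed new method: photolysis of the thiohydroxamate (Barton) ester releases CO2 and the nucleophilic neopentyl C15 radical, which adds to an unsubstituted vinylic carbon of 13 (the two C–H sites are equivalent, so one regioisomer); the captodative α‑methoxy/α‑acyl adduct radical either takes up the pyridylthio group (chain transfer) and then loses pyridine‑2‑thiol, the better leaving group than methoxide, or enolises to a semiquinone that excess 13 oxidises, in both cases restoring the quinone with both oxygens already in place. The closest known reactions are Barton‑ester photolysis trapped by p‑benzoquinone and Minisci/Jacobsen–Torssell‑type quinone alkylation; 2,5‑dialkoxyquinones have not been used as the acceptor. The radical cannot cyclise onto C4=CH2 because the two groups are 1,3‑trans on ring B.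

**Step 11**
Reactants: 14
Product: 15 5‑epi‑ilimaquinone (target)
Conditions: 70% HClO4 (about 10 equiv), THF–H2O, 0 °C → rt, quenched at full conversion
Reagents that add atoms: water, O
Why: Regioselective acid hydrolysis (addition–elimination) of the vinylogous ester next to the alkyl group, as in the known 2,5‑dimethoxy‑3‑alkylquinone → 2‑hydroxy‑5‑methoxy conversion. The THF‑diluted acid and short contact time are chosen to spare the exocyclic alkene.

**Compound list**
1 | pent‑1‑en‑3‑one | C=CC(=O)CC | starting material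
2 | (Z)‑3‑(tert‑butyldimethylsilyloxy)penta‑1,3‑diene | C/C=C(/C=C)O[Si](C)(C)C(C)(C)C | intermediate
3 | (R)‑(−)‑carvone | CC1=CC[C@H](CC1=O)C(C)=C | starting material
4 | cis Diels–Alder adduct (2α‑isopropenyl, 5α‑Me, 10α‑H, 9β‑Me, 8‑OTBS, Δ7, 4‑one) | O=C1C[C@H](C(C)=C)C[C@H]2[C@@H](C)C(O[Si](C)(C)C(C)(C)C)=CC[C@@]12C | intermediate
5 | 4‑(triethylsilyloxy)‑4‑(trimethylsilylmethyl) derivative of 4 | C[Si](C)(C)CC1(O[Si](CC)(CC)CC)C[C@H](C(C)=C)C[C@H]2[C@@H](C)C(O[Si](C)(C)C(C)(C)C)=CC[C@@]12C | intermediate
6 | Δ6‑8‑one enone, C4 masked, 2α‑isopropenyl | C[Si](C)(C)CC1(O[Si](CC)(CC)CC)C[C@H](C(C)=C)C[C@H]2[C@@H](C)C(=O)C=C[C@@]12C | intermediate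
7 | dealkenylated enone | C[Si](C)(C)CC1(O[Si](CC)(CC)CC)CCC[C@H]2[C@@H](C)C(=O)C=C[C@@]12C | intermediate
8 | benzyl bromoacetate | BrCC(=O)OCc1ccccc1 | starting material
9 | 9α‑CH2CO2Bn‑9β‑Me enone | C[Si](C)(C)CC1(O[Si](CC)(CC)CC)CCC[C@H]2[C@](C)(CC(=O)OCc3ccccc3)C(=O)C=C[C@@]12C | intermediate
10 | 8‑methylene‑Δ6 diene ester | C[Si](C)(C)CC1(O[Si](CC)(CC)CC)CCC[C@H]2[C@](C)(CC(=O)OCc3ccccc3)C(=C)C=C[C@@]12C | intermediate
11 | saturated acid, 8β‑Me, C4 masked | C[Si](C)(C)CC1(O[Si](CC)(CC)CC)CCC[C@H]2[C@](C)(CC(=O)O)[C@@H](C)CC[C@@]12C | intermediate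
12 | 2‑[(1R,2S,4aR,8aS)‑1,2,4a‑trimethyl‑5‑methylidenedecahydronaphthalen‑1‑yl]acetic acid | C=C1CCC[C@H]2[C@](C)(CC(=O)O)[C@@H](C)CC[C@@]12C | intermediate
13 | 2,5‑dimethoxy‑1,4‑benzoquinone | COC1=CC(=O)C(OC)=CC1=O | starting material
14 | 2,5‑dimethoxy‑3‑(decalinylmethyl)‑1,4‑benzoquinone | C=C1CCC[C@H]2[C@](C)(CC3=C(OC)C(=O)C=C(OC)C3=O)[C@@H](C)CC[C@@]12C | intermediate
15 | 5‑epi‑ilimaquinone, 2‑hydroxy‑5‑methoxy‑3‑{[(1R,2S,4aR,8aS)‑1,2,4a‑trimethyl‑5‑methylidenedecahydronaphthalen‑1‑yl]methyl}‑1,4‑benzoquinone | C=C1CCC[C@H]2[C@](C)(CC3=C(O)C(=O)C=C(OC)C3=O)[C@@H](C)CC[C@@]12C | target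

**Totals**
Total steps: 11. Longest linear sequence: 11 (steps 1–11 from pent‑1‑en‑3‑one; 10 steps from (R)‑carvone).

**Steps most likely to fail, with fallbacks**
1. Step 10 (proposed new coupling): the electron‑rich dimethoxyquinone may trap the neopentyl radical too slowly or give pyridylthio by‑products. Fallback (known chemistry): trap the same photogenerated radical with p‑benzoquinone, the documented Barton‑ester/quinone addition giving the 2‑alkyl‑3‑(2‑pyridylthio)quinone, then install the 5‑OMe and 2‑OH stepwise on that adduct with methoxide and hydrolysis (about three extra steps).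
2. Step 6 (C9 alkylation): the α face also carries the 5α‑methyl, so face selectivity could erode or invert. Fallback: reverse the order of introduction. Use 2‑(TBSO)buta‑1,3‑diene in step 2, then alkylate C9 first with 8 and second with MeI, so the preferred face is used for the group that must end up on it.
3. Step 8 (C8 hydrogenation): the α face next to C8 carries the 9α‑CH2CO2Bn arm, so the facial preference could be low or reversed, and Pd may isomerise the diene. Fallback: substrate‑directed homogeneous hydrogenation of 10 with Crabtree's catalyst, [Ir(cod)(PCy3)(py)]PF6, H2, CH2Cl2. The ester carbonyl on the α arm delivers hydrogen to the α face and fixes 8β‑Me. A separate H2, Pd/C hydrogenolysis of the benzyl ester follows (one extra step).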